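Rings are lettered A (2,4,6-trihydroxyphenyl end) to F. The route rests on cutting ring E out of the chain as 3,4,5-trimethoxybenzyne: ring E carries the ring D ether oxygen on C1, the ring F ether oxygen on the neighbouring C2 and hydroxyls on C3 to C5, which is exactly this aryne after vicinal uptake of two groups. In one operation the key step joins the hindered ring D phenoxide oxygen to C1 and places iodine on C2, the carbon that must later carry ring F. Its precursor is the permethylated A-B-C-D tetramer with a single free hydroxyl on ring D between two methoxy groups, assembled by three CuI-catalysed coupling and Dakin oxidation cycles.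

Key step: step 10

Remarks on the chemistry
- Rings C and E are numbered C1 (oxygen to the earlier ring), C2 (oxygen to the later ring), C3 to C5 (oxygenated), C6 (hydrogen). The target has no stereocentre.
- Ring-by-ring comparison shows that tetramer phenol 13, silyl triflate 18 and pentamer iodide 23, as drawn in the compound list, map onto the target without any change of substituent position.
- Assumption: compounds 1, 2, 6, 14, 19 and 27 are purchased. Methyl ethers are the only protecting groups.
- Design choices: in rings B, C and D a formyl group both activates the aryl bromide for coupling and serves as the masked hydroxyl. The phenoxide for step 10 is made with KH, so that hydrogen is the only co-product and no conjugate acid stays in the flask. Ring F carries no further ether link, so it is brought in with its final oxygenation pattern as aryl iodide 27.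

Step 1
Reactants: 1 2,4,6-trimethoxyphenol; 2 4-bromo-2,6-dimethoxybenzaldehyde
Product: 3 2,6-dimethoxy-4-(2,4,6-trimethoxyphenoxy)benzaldehyde (A-B aldehyde)
Conditions: CuI (10 mol%), picolinic acid (20 mol%), K3PO4, DMSO, 90 °C, argon
Reagents that add atoms: none
Why: Ullmann-type diaryl ether coupling, in which CuI with picolinic acid accepts the di-ortho-methoxy phenol and the bromide is unhindered and activated by its para formyl group.

Step 2
Reactants: 3 A-B aldehyde
Product: 5 2,6-dimethoxy-4-(2,4,6-trimethoxyphenoxy)phenol (A-B phenol), via aryl formate 4 (not isolated)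
Conditions: 30% aq H2O2, H2SO4 (cat.), MeOH/CH2Cl2, rt
Reagents that add atoms: hydrogen peroxide, OO
Why: Dakin oxidation, a Baeyer-Villiger-type migration of the electron-rich 2,6-dimethoxyaryl group in the peroxide adduct of the aldehyde, followed by acid methanolysis of formate 4, should free the ring B hydroxyl.

Step 3
Reactants: 6 5-bromo-1,2,3-trimethoxybenzene
Product: 7 6-bromo-2,3,4-trimethoxybenzaldehyde
Conditions: Cl2CHOMe, TiCl4, CH2Cl2, 0 °C to rt; then H2O
Reagents that add atoms: dichloromethyl methyl ether, COC(Cl)Cl; water, O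
Why: Rieche formylation, for which the two open ring positions are equivalent and each is ortho and para to a methoxy group, so a single aldehyde with bromine ortho to the formyl group should form.

Step 4
Reactants: 5 A-B phenol; 7 6-bromo-2,3,4-trimethoxybenzaldehyde
Product: 8 6-[2,6-dimethoxy-4-(2,4,6-trimethoxyphenoxy)phenoxy]-2,3,4-trimethoxybenzaldehyde (A-B-C aldehyde with formyl on ring C C2)
Conditions: CuI (20 mol%), picolinic acid (40 mol%), K3PO4, DMSO, 100 °C, argon
Reagents that add atoms: none
Why: Ullmann-type coupling in which the ortho formyl group activates the C-Br bond and the hindered phenol is the nucleophilic partner, the arrangement that the CuI/picolinic acid system tolerates best.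

Step 5
Reactants: 8 A-B-C aldehyde
Product: 10 6-[2,6-dimethoxy-4-(2,4,6-trimethoxyphenoxy)phenoxy]-2,3,4-trimethoxyphenol (A-B-C phenol), via aryl formate 9 (not isolated)
Conditions: 30% aq H2O2, H2SO4 (cat.), MeOH/CH2Cl2, rt
Reagents that add atoms: hydrogen peroxide, OO
Why: Dakin oxidation of an aldehyde flanked by aryloxy and methoxy groups, whose very electron-rich aryl group migrates readily, should place the hydroxyl on ring C C2.

Step 6
Reactants: 10 A-B-C phenol; 2 4-bromo-2,6-dimethoxybenzaldehyde
Product: 11 4-{6-[2,6-dimethoxy-4-(2,4,6-trimethoxyphenoxy)phenoxy]-2,3,4-trimethoxyphenoxy}-2,6-dimethoxybenzaldehyde (A-B-C-D aldehyde)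
Conditions: CuI (20 mol%), picolinic acid (40 mol%), K3PO4, DMSO, 100 °C, argon
Reagents that add atoms: none
Why: Ullmann-type coupling of a doubly ortho-substituted phenol with the same unhindered, formyl-activated bromide as in step 1.

Step 7
Reactants: 11 A-B-C-D aldehyde
Product: 13 4-{6-[2,6-dimethoxy-4-(2,4,6-trimethoxyphenoxy)phenoxy]-2,3,4-trimethoxyphenoxy}-2,6-dimethoxyphenol (A-B-C-D tetramer phenol), via aryl formate 12 (not isolated)
Conditions: 30% aq H2O2, H2SO4 (cat.), MeOH/CH2Cl2, rt
Reagents that add atoms: hydrogen peroxide, OO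
Why: Dakin oxidation as in step 2 should turn the ring D formyl group into the hydroxyl that sits between two methoxy groups.

Step 8
Reactants: 14 3,4,5-trimethoxyphenol
Product: 15 2-bromo-3,4,5-trimethoxyphenol
Conditions: NBS (1.0 equiv), CH2Cl2, -78 °C to 0 °C
Reagents that add atoms: N-bromosuccinimide, O=C1CCC(=O)N1Br
Why: Electrophilic aromatic bromination at one of the two equivalent positions ortho to the hydroxyl, with one equivalent of NBS at low temperature to hold the reaction at the monobromide.

Step 9
Reactants: 15 2-bromo-3,4,5-trimethoxyphenol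
Product: 18 3,4,5-trimethoxy-2-(trimethylsilyl)phenyl trifluoromethanesulfonate, via O-trimethylsilyl ether 16 (not isolated), via lithium silylphenoxide 17 (not isolated)
Conditions: HMDS, THF, 70 °C, then evaporate; n-BuLi, THF, -100 °C; Tf2O, -100 °C to rt
Reagents that add atoms: hexamethyldisilazane, C[Si](C)(C)N[Si](C)(C)C; triflic anhydride, O=S(=O)(OS(=O)(=O)C(F)(F)F)C(F)(F)F
Why: O-silylation, bromine-lithium exchange, retro-Brook 1,3-shift of silicon from oxygen to the lithiated carbon and O-triflation of phenoxide 17 form the standard one-pot entry to ortho-silylaryl triflates, and exchange at -100 °C is faster than any other attack of n-BuLi on the ring.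

Step 10
Reactants: 13 A-B-C-D tetramer phenol; 18 3,4,5-trimethoxy-2-(trimethylsilyl)phenyl trifluoromethanesulfonate; 19 iodopentafluorobenzene
Product: 23 A-to-E pentamer iodide (ring D oxygen of 13 bonded to C1 of a 2-iodo-3,4,5-trimethoxyphenyl ring E), via potassium phenoxide 20 (not isolated), via 3,4,5-trimethoxybenzyne 21 (not isolated), via aryl potassium adduct 22 (not isolated)
Conditions: KH (1.0 equiv), THF, 0 °C; then 19 (3 equiv), KF, 18-crown-6, THF, -20 °C to rt, slow addition of 18 (2 equiv)
Reagents that add atoms: none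
Why: Proposed new method: fluoride attacks silicon of 18 and triflate leaves to give aryne 21, phenoxide 20 adds to C1 (the aryne carbon remote from the C3 methoxy group), and the aryl potassium 22 formed at C2 takes iodine from 19 through a halogen-ate transfer, so the C1-O and C2-I bonds form in one operation. The closest known reaction types are fluoride-triggered aryne 1,2-difunctionalisations in which a sulfur or nitrogen nucleophile adds and the aryl anion is halogenated by a perfluoroaryl halide, together with the O-arylation of phenols by silylaryl triflates. No ring is closed and no stereocentre is formed. Site selectivity should follow from the C3 methoxy group, whose inductive pull makes C1 the flatter, more electrophilic aryne carbon and stabilises the negative charge that develops at C2. Iodination should win over protonation because the phenoxide is preformed with KH, the medium (THF, KF, 18-crown-6) offers no acidic hydrogen, and 19 is in excess. The doubly ortho-substituted phenoxide is expected to add to the aryne faster than it attacks a C-F carbon of 19 at or below room temperature, and the aryne, unlike a CuI-catalysed coupling, is little affected by that hindrance.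

Step 11
Reactants: 23 A-to-E pentamer iodide
Product: 26 A-to-E pentamer phenol (hydroxyl on ring E C2 in place of iodine), via arylmagnesium chloride 24 (not isolated), via dimethyl arylboronate 25 (not isolated)
Conditions: i-PrMgCl·LiCl, THF, -20 °C; B(OMe)3, -20 °C to rt; 30% aq H2O2, aq NaOH, 0 °C
Reagents that add atoms: hydrogen peroxide, OO
Why: Iodine-magnesium exchange (helped by the two flanking oxygens), trapping of Grignard reagent 24 with B(OMe)3 and oxidation of boronate 25 with aryl migration from boron to oxygen make up the standard aryl halide to phenol sequence, and methyl and diaryl ethers are inert to all three reagents.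

Step 12
Reactants: 26 A-to-E pentamer phenol; 27 5-iodo-1,2,3-trimethoxybenzene
Product: 28 hexadeca-O-methyl ether of the target (ring E C2 oxygen of 26 bonded to a 3,4,5-trimethoxyphenyl ring F)
Conditions: CuI (20 mol%), picolinic acid (40 mol%), K3PO4, DMSO, 90 °C, argon
Reagents that add atoms: none
Why: Ullmann-type diaryl ether coupling in which the doubly ortho-substituted phenol is again the nucleophilic partner, as in step 6, and the aryl halide has no ortho substituent and carries iodine, the more reactive leaving group, to make up for the missing formyl activation.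

Step 13
Reactants: 28 hexadeca-O-methyl ether of the target
Product: 29 target hexamer CNP0114537.0
Conditions: BBr3 (excess), CH2Cl2, -78 °C to rt; then MeOH, H2O, argon
Reagents that add atoms: none
Why: Exhaustive Lewis acid demethylation of aryl methyl ethers (bromide attacks the methyl group of each boron-complexed ether) should remove all sixteen methyl groups, while the five diaryl ether links, which offer no sp3 carbon for bromide attack, stay intact.

Compound list
1 | 2,4,6-trimethoxyphenol | COc1cc(OC)c(O)c(OC)c1 | starting material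
2 | 4-bromo-2,6-dimethoxybenzaldehyde | COc1cc(Br)cc(OC)c1C=O | starting material
3 | 2,6-dimethoxy-4-(2,4,6-trimethoxyphenoxy)benzaldehyde (A-B aldehyde) | COc1cc(OC)c(Oc2cc(OC)c(C=O)c(OC)c2)c(OC)c1 | intermediate
4 | 2,6-dimethoxy-4-(2,4,6-trimethoxyphenoxy)phenyl formate (formed in the flask) | COc1cc(OC)c(Oc2cc(OC)c(OC=O)c(OC)c2)c(OC)c1 | intermediate
5 | 2,6-dimethoxy-4-(2,4,6-trimethoxyphenoxy)phenol (A-B phenol) | COc1cc(OC)c(Oc2cc(OC)c(O)c(OC)c2)c(OC)c1 | intermediate
6 | 5-bromo-1,2,3-trimethoxybenzene | COc1cc(Br)cc(OC)c1OC | starting material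
7 | 6-bromo-2,3,4-trimethoxybenzaldehyde | COc1cc(Br)c(C=O)c(OC)c1OC | intermediate
8 | 6-[2,6-dimethoxy-4-(2,4,6-trimethoxyphenoxy)phenoxy]-2,3,4-trimethoxybenzaldehyde (A-B-C aldehyde) | COc1cc(OC)c(Oc2cc(OC)c(Oc3cc(OC)c(OC)c(OC)c3C=O)c(OC)c2)c(OC)c1 | intermediate
9 | 6-[2,6-dimethoxy-4-(2,4,6-trimethoxyphenoxy)phenoxy]-2,3,4-trimethoxyphenyl formate (formed in the flask) | COc1cc(OC)c(Oc2cc(OC)c(Oc3cc(OC)c(OC)c(OC)c3OC=O)c(OC)c2)c(OC)c1 | intermediate
10 | 6-[2,6-dimethoxy-4-(2,4,6-trimethoxyphenoxy)phenoxy]-2,3,4-trimethoxyphenol (A-B-C phenol) | COc1cc(OC)c(Oc2cc(OC)c(Oc3cc(OC)c(OC)c(OC)c3O)c(OC)c2)c(OC)c1 | intermediate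
11 | 4-{6-[2,6-dimethoxy-4-(2,4,6-trimethoxyphenoxy)phenoxy]-2,3,4-trimethoxyphenoxy}-2,6-dimethoxybenzaldehyde (A-B-C-D aldehyde) | COc1cc(OC)c(Oc2cc(OC)c(Oc3cc(OC)c(OC)c(OC)c3Oc3cc(OC)c(C=O)c(OC)c3)c(OC)c2)c(OC)c1 | intermediate
12 | formate ester of tetramer phenol 13 (formed in the flask) | COc1cc(OC)c(Oc2cc(OC)c(Oc3cc(OC)c(OC)c(OC)c3Oc3cc(OC)c(OC=O)c(OC)c3)c(OC)c2)c(OC)c1 | intermediate
13 | 4-{6-[2,6-dimethoxy-4-(2,4,6-trimethoxyphenoxy)phenoxy]-2,3,4-trimethoxyphenoxy}-2,6-dimethoxyphenol (A-B-C-D tetramer phenol) | COc1cc(OC)c(Oc2cc(OC)c(Oc3cc(OC)c(OC)c(OC)c3Oc3cc(OC)c(O)c(OC)c3)c(OC)c2)c(OC)c1 | intermediate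
14 | 3,4,5-trimethoxyphenol | COc1cc(O)cc(OC)c1OC | starting material
15 | 2-bromo-3,4,5-trimethoxyphenol | COc1cc(O)c(Br)c(OC)c1OC | intermediate
16 | (2-bromo-3,4,5-trimethoxyphenoxy)trimethylsilane (formed in the flask) | COc1cc(O[Si](C)(C)C)c(Br)c(OC)c1OC | intermediate
17 | lithium 3,4,5-trimethoxy-2-(trimethylsilyl)phenoxide (formed in the flask) | COc1cc([O-])c([Si](C)(C)C)c(OC)c1OC.[Li+] | intermediate
18 | 3,4,5-trimethoxy-2-(trimethylsilyl)phenyl trifluoromethanesulfonate | COc1cc(OS(=O)(=O)C(F)(F)F)c([Si](C)(C)C)c(OC)c1OC | intermediate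
19 | iodopentafluorobenzene | Fc1c(F)c(F)c(I)c(F)c1F | starting material
20 | potassium phenoxide of tetramer 13 (formed in the flask) | COc1cc(OC)c(Oc2cc(OC)c(Oc3cc(OC)c(OC)c(OC)c3Oc3cc(OC)c([O-])c(OC)c3)c(OC)c2)c(OC)c1.[K+] | intermediate
21 | 3,4,5-trimethoxybenzyne (1,2-didehydro-3,4,5-trimethoxybenzene, formed in the flask) | COC1=C(OC)C(OC)=CC#C1 | intermediate
22 | aryl potassium adduct of 20 and 21, carbanion at ring E C2 (formed in the flask) | COc1cc(OC)c(Oc2cc(OC)c(Oc3cc(OC)c(OC)c(OC)c3Oc3cc(OC)c(Oc4cc(OC)c(OC)c(OC)[c-]4)c(OC)c3)c(OC)c2)c(OC)c1.[K+] | intermediate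
23 | A-to-E pentamer iodide (2-iodo-3,4,5-trimethoxyphenyl ether of 13) | COc1cc(OC)c(Oc2cc(OC)c(Oc3cc(OC)c(OC)c(OC)c3Oc3cc(OC)c(Oc4cc(OC)c(OC)c(OC)c4I)c(OC)c3)c(OC)c2)c(OC)c1 | intermediate
24 | arylmagnesium chloride from 23, magnesium at ring E C2 (formed in the flask) | COc1cc(OC)c(Oc2cc(OC)c(Oc3cc(OC)c(OC)c(OC)c3Oc3cc(OC)c(Oc4cc(OC)c(OC)c(OC)c4[Mg]Cl)c(OC)c3)c(OC)c2)c(OC)c1 | intermediate
25 | dimethyl arylboronate from 24, boron at ring E C2 (formed in the flask) | COc1cc(OC)c(Oc2cc(OC)c(Oc3cc(OC)c(OC)c(OC)c3Oc3cc(OC)c(Oc4cc(OC)c(OC)c(OC)c4B(OC)OC)c(OC)c3)c(OC)c2)c(OC)c1 | intermediate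
26 | A-to-E pentamer phenol (hydroxyl on ring E C2) | COc1cc(OC)c(Oc2cc(OC)c(Oc3cc(OC)c(OC)c(OC)c3Oc3cc(OC)c(Oc4cc(OC)c(OC)c(OC)c4O)c(OC)c3)c(OC)c2)c(OC)c1 | intermediate
27 | 5-iodo-1,2,3-trimethoxybenzene | COc1cc(I)cc(OC)c1OC | starting material
28 | hexadeca-O-methyl ether of the target (A-to-F hexamer) | COc1cc(OC)c(Oc2cc(OC)c(Oc3cc(OC)c(OC)c(OC)c3Oc3cc(OC)c(Oc4cc(OC)c(OC)c(OC)c4Oc4cc(OC)c(OC)c(OC)c4)c(OC)c3)c(OC)c2)c(OC)c1 | intermediate
29 | CNP0114537.0, free hexadecahydroxy hexamer | Oc1cc(O)c(Oc2cc(O)c(Oc3cc(O)c(O)c(O)c3Oc3cc(O)c(Oc4cc(O)c(O)c(O)c4Oc4cc(O)c(O)c(O)c4)c(O)c3)c(O)c2)c(O)c1 | target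

Total step count: 13.
Longest linear sequence: 10 steps (steps 1, 2, 4, 5, 6, 7, 10, 11, 12, 13).

Steps most likely to fail

Step 10 (the proposed new method). Three processes may divert it: the aryl anion may be protonated before it meets the iodine donor; the phenoxide may be consumed by substitution at a C-F carbon of the iodine donor; and the aryne may be used up by the released pentafluorophenyl anion or by the aryl anion itself. The fallback uses only the known operations already used for ring C. It sets out from tetramer phenol 13, which is coupled with bromoaldehyde 7 (CuI, picolinic acid, K3PO4, DMSO, 100 °C) to give the A-to-E pentamer aldehyde F1, with the formyl group on ring E C2. Dakin oxidation (30% aq H2O2, cat. H2SO4, MeOH/CH2Cl2) through the aryl formate F2 then gives pentamer phenol 26, where the route is rejoined before step 12; steps 10 and 11 are not needed on this path.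

Step 4. Both partners are ortho-substituted, so the CuI-catalysed C-O bond formation may be slow, and reductive loss of bromine from 7 and oxidative loss of the electron-rich phenol may then take over. The fallback replaces the CuI-catalysed coupling by an uncatalysed nucleophilic aromatic substitution. It sets out from phenol 5, which is heated with 6-fluoro-2,3,4-trimethoxybenzaldehyde F3 (made by Rieche formylation of purchased 5-fluoro-1,2,3-trimethoxybenzene, COc1cc(F)cc(OC)c1OC) and Cs2CO3 in DMF at 110 °C. The ortho formyl group stabilises the Meisenheimer adduct, fluoride leaves, and the route is rejoined at aldehyde 8.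

Step 13. Cleavage of sixteen ethers may stop short, and the free polyphenol, which contains three pyrogallol-type rings, may be lost to air oxidation during isolation from under-cleaved material. The fallback changes the isolation strategy and sets out from 28. After BBr3 treatment the crude polyphenol is not isolated but acetylated in the same flask (Ac2O, pyridine, DMAP) to the hexadecaacetate F4, which is stable to air and can be purified on silica, with under-cleaved material removed. Acid methanolysis (HCl in degassed MeOH, rt) then returns the route to target 29.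

Further compounds
F1 | step 10 | A-to-E pentamer aldehyde (6-aryloxy-2,3,4-trimethoxybenzaldehyde, aryl being the ring D residue of 13) | COc1cc(OC)c(Oc2cc(OC)c(Oc3cc(OC)c(OC)c(OC)c3Oc3cc(OC)c(Oc4cc(OC)c(OC)c(OC)c4C=O)c(OC)c3)c(OC)c2)c(OC)c1
F2 | step 10 | formate ester of pentamer phenol 26 | COc1cc(OC)c(Oc2cc(OC)c(Oc3cc(OC)c(OC)c(OC)c3Oc3cc(OC)c(Oc4cc(OC)c(OC)c(OC)c4OC=O)c(OC)c3)c(OC)c2)c(OC)c1
F3 | step 4 | 6-fluoro-2,3,4-trimethoxybenzaldehyde | COc1cc(F)c(C=O)c(OC)c1OC
F4 | step 13 | hexadecaacetate of the target | CC(=O)Oc1cc(OC(C)=O)c(Oc2cc(OC(C)=O)c(Oc3cc(OC(C)=O)c(OC(C)=O)c(OC(C)=O)c3Oc3cc(OC(C)=O)c(Oc4cc(OC(C)=O)c(OC(C)=O)c(OC(C)=O)c4Oc4cc(OC(C)=O)c(OC(C)=O)c(OC(C)=O)c4)c(OC(C)=O)c3)c(OC(C)=O)c2)c(OC(C)=O)c1
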